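Freeze one number and run the flask on it: the feed, the concentration of J turned into X and G per second, read from the last winter reading as 3.33 mM/s.

in all of them: L 19 mM (held); Z 25 mM

| charge | J | remark | time |
|---|---|---|---|
| winter | 0.75 M | run made earlier |  |
| flask | 0.50 M |  | 10 min |

winter run (percent of the J charged)

| time / s | X / % | G / % |
|---|---|---|
| 10.0 | 4.5 | 0.4 |
| 20.0 | 9.0 | 1.1 |
| 30.0 | 14.6 | 1.0 |
| 60.0 | 26.9 | 1.2 |
| 120 | 50.1 | 3.1 |

(standard deviation of a reading: 0.5 percentage points)

- at the start none of L is in solution
- a reading or a percentage of X counts all its forms, free or not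

1. ratio of X to G at 2.5 s
2. ratio of X to G at 10 min
3. which of X and G there is more of at 10 min

The winter total of X and G at 120 s is nearly twice the total at 60.0 s, so the winter rate reads steady while J fell, a zero-order stretch, and the reckoning here carries it over to the flask.

In the first instants of the flask, the reckoning at the feed puts 1.67% of the J charged as turned by 2.5 s, a figure that takes the feed as running from the start, though at the start none of L is in solution. The winter G at 10.0 s reads 0.4% with a scatter of 0.5 percentage points, so the early ratio stands poorly on the readings.

Through the middle, the flask's J charge of 0.50 M divided by the feed gives a reckoned span of 2.51 min, with X ahead on the winter ratio of X to G at 120 s, which reads 16.2.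

On this reckoning the end comes early: after that span the flask has 7.49 min to go, in which X may pass over to G, so this reckoning commits to X in the lead and a late ratio at or below the winter reading.

The forecast gave 12 at 2.5 s (range 5 to 24), 13 at 10 min (range 3 to 21), and X in the lead: “X should then stay dominant”.

The flask gives 31.1 at 2.5 s and 8.21 at 10 min, with X ahead.

    J + Q ⇌ G (K = 147 /M, k = 0.0334 /M/s)
    L ⇌ Q, rate k2*(csat - [Q]) (kL = 0.276 /s)
    E ⇌ X, rate k3*(cs3 - [X]) while solid is left; crystals form when [X] > cs3 (solubility = 0.250 M, k = 0.170 /s)
    X + Z ⇌ G + Z, rate k4*[Z]*[X] forward; the back reaction follows from the equilibrium constant (k = 0.0103 /M/s)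
    J + Q ⇌ X (K = 325 /M, k = 1.05 /M/s)

While Q, the dissolved L, climbed to 0.00923 M at 1.00 min, J and Q made X in the flask, and J stood at 64.0% against the 60.1% that the feed gives. By 5.00 min the flask held J at 10.0% and Q at 0.0183 M, and from there to 10.0 min X went from 83.4% to 82.1% while G rose from 6.56% to 9.99%. The neighbour with 0.010 M of Z, charged with the same J and L and so reckoned with the same span of 2.51 min, ended at 10 min with J at 7.9%, G at 7.29% and a ratio of 11.6.

All runs are simulated for an exercise; the scatter is artificial.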